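**Retrosynthetic overview**

1. Target 26 ⇒ ring B opened at O2–C3 and C3–C4: chloroenone 15 (C4 still a methyl group, C1 a protected aldehyde enol) plus dienoyl donor 23; the lactone enol and the C7 hydroxyl are unmasked last.
2. Feature used: in ring A (C4a–C5–C6–C7–C8–C8a) the C7 tertiary oxygen and C4a of the C4a=C5–C6(=O) enone stand 1,4 to each other, and the C8 lactone is cis to that oxygen. This is the pattern left when the oxygen bridge of a 7-oxabicyclo[2.2.1]heptan-2-one (bridgeheads C7 and C4a) is opened by β-elimination (13 ⇒ 14).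
3. The oxabicycle ⇒ [4+2] addition of silyloxyfuran 2 (gives C7, C6, C5, C4a, the C7 methyl and C4) to (E)-enal 11 (gives C8, C8a, C1 and the lactone), forming C7–C8 and C4a–C8a. Chlorine enters at C5 through the silyl enol ether of the adduct.
4. 11 ⇒ vinyl bromide 8 + alkenylboronate 9; 8 ⇒ ethyl (S)-3-hydroxybutanoate 3 (C6′). Side chain 23 ⇒ (S)-2-methylbutan-1-ol 16.
5. Ring order: lactone (step 3), oxabicycle holding ring A (step 7), bridge opening (step 9), ring B (step 16).

Key step: step 7

Locants: isochromene numbering of the target is used for all intermediates (O2; C1 = OCH=; C3 carries the dienyl chain; C5–Cl; C6 ketone; C7 carbinol; C8 carries lactone carbon C3′); primed locants belong to the lactone. PMB = 4-methoxybenzyl, TBS = tert-butyldimethylsilyl, TES = triethylsilyl.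

Assumption: C3′ of the β-keto lactone is a labile centre that equilibrates through the enol; it is delivered under thermodynamic control in the last step, and the drawn (3′R) epimer is taken to be the favoured one. Compound 14 is drawn as its hydroxymethylene (enol) tautomer; the enol geometry there and in 15 is of no consequence.

**Route**

Step 1
Reactants: 1 2,5-dimethylfuran-3(2H)-one
Product: 2 tert-butyl[(2,5-dimethylfuran-3-yl)oxy]dimethylsilane
Conditions: tBuMe2SiOTf, Et3N, CH2Cl2, 0 °C
Reagents that add atoms: tert-butyldimethylsilyl trifluoromethanesulfonate, CC(C)(C)[Si](C)(C)OS(=O)(=O)C(F)(F)F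
Why: O-silylation of the enolisable furan-3(2H)-one with a silyl triflate and an amine base traps the aromatic 3-oxyfuran tautomer (silyl enol ether formation), the usual access to 3-silyloxyfurans; no stereocentre is formed.

Step 2
Reactants: 3 ethyl (S)-3-hydroxybutanoate; 4 tert-butyl acetate
Product: 5 tert-butyl (S)-5-hydroxy-3-oxohexanoate
Conditions: 4 (3.5 equiv), LiN(iPr)2 (3.5 equiv), THF, −78 °C; then 3, −78 → −30 °C; AcOH
Reagents that add atoms: none
Why: crossed Claisen condensation in which the lithium enolate of 4, used in excess to absorb the hydroxyl proton and the acidic β-keto ester, acylates at the ethyl ester and leaves the carbinol centre (future C6′) of 3 untouched.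

Step 3
Reactants: 5 tert-butyl (S)-5-hydroxy-3-oxohexanoate
Product: 6 (S)-6-methyloxane-2,4-dione
Conditions: CF3CO2H, CH2Cl2, 23 °C
Reagents that add atoms: none
Why: acid cleaves the tert-butyl ester and the δ-hydroxy acid lactonises to the β-keto-δ-lactone (acid-catalysed lactonisation); C6′ is not involved.

Step 4
Reactants: 6 (S)-6-methyloxane-2,4-dione
Product: 7 (S)-4-[(4-methoxybenzyl)oxy]-6-methyl-5,6-dihydro-2H-pyran-2-one
Conditions: 4-methoxybenzyl alcohol, PPh3, iPrO2C–N=N–CO2iPr, THF, 0 → 23 °C
Reagents that add atoms: 4-methoxybenzyl alcohol, COc1ccc(CO)cc1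
Why: Mitsunobu alkylation of the acidic enol (a vinylogous acid) takes place on the 4-oxygen and gives the conjugated 4-alkoxy-dihydropyranone; the PMB enol ether is chosen because mild acid removes it at the end, which a methyl enol ether would not allow.

Step 5
Reactants: 7 (S)-4-[(4-methoxybenzyl)oxy]-6-methyl-5,6-dihydro-2H-pyran-2-one
Product: 8 (S)-3-bromo-4-[(4-methoxybenzyl)oxy]-6-methyl-5,6-dihydro-2H-pyran-2-one
Conditions: NBS, CH2Cl2, 0 → 23 °C, dark
Reagents that add atoms: N-bromosuccinimide, O=C1CCC(=O)N1Br
Why: electrophilic bromination at the electron-rich α-carbon C3′ of the β-alkoxy enoate, followed by loss of the C3′ proton, gives the vinyl bromide needed for cross-coupling.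

Step 6
Reactants: 8 (S)-3-bromo-4-[(4-methoxybenzyl)oxy]-6-methyl-5,6-dihydro-2H-pyran-2-one; 9 2-[(E)-3,3-diethoxyprop-1-en-1-yl]-4,4,5,5-tetramethyl-1,3,2-dioxaborolane
Product: 11 (E)-3-[(6S)-4-(4-methoxybenzyloxy)-6-methyl-2-oxo-5,6-dihydro-2H-pyran-3-yl]prop-2-enal, via acetal 10 (not isolated)
Conditions: PdCl2(dppf) ([1,1′-bis(diphenylphosphino)ferrocene]dichloropalladium, 5 mol%), K3PO4, THF/H2O (10:1), 60 °C; then 1 M HCl, THF, 0 °C
Reagents that add atoms: water, O
Why: Suzuki–Miyaura coupling of the vinyl bromide with the (E)-alkenylboronate proceeds with retention of alkene geometry, and dilute acid then hydrolyses the acrolein acetal to the (E)-enal without touching the PMB enol ether.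

Step 7
Reactants: 2 tert-butyl[(2,5-dimethylfuran-3-yl)oxy]dimethylsilane; 11 (E)-3-[(6S)-4-(4-methoxybenzyloxy)-6-methyl-2-oxo-5,6-dihydro-2H-pyran-3-yl]prop-2-enal
Product: 12 endo [4+2] adduct: 2-(tert-butyldimethylsilyloxy)-1,4-dimethyl-7-oxabicyclo[2.2.1]hept-2-ene with 5-endo formyl and 6-exo lactone (PMB enol ether); bridgeheads are C7 and C4a, and the bridge oxygen is syn to the lactone
Conditions: 2 (1.5 equiv), (2R,5R)-5-benzyl-2-tert-butyl-3-methylimidazolidin-4-one·CF3CO2H (20 mol%), CH2Cl2, −40 °C; cold filtration through Et3N-deactivated silica; used at once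
Reagents that add atoms: none
Why: Proposed new method: the chiral imidazolidinone condenses with 11 to an (E)-iminium ion whose lowered LUMO should allow a normal-demand, strongly asynchronous [4+2] addition of the electron-rich furan 2, in which furan C2 (next to the silyloxy group, largest HOMO coefficient) bonds to the β-carbon (C7–C8) and the resulting enamine carbon then bonds to the oxocarbenium carbon (C4a–C8a); the closest known reaction types are the iminium-catalysed Diels–Alder reaction of (E)-enals with dienes and the iminium-catalysed Mukaiyama–Michael addition of silyloxyfurans to enals. Ring A (six-membered carbocycle C7–C6–C5–C4a–C8a–C8) and the oxolane ring (O–C7–C8–C8a–C4a) of the 7-oxabicyclo[2.2.1]heptene are both closed by this suprafacial–suprafacial cycloaddition, at the moment the C4a–C8a bond forms. C8 is set by the catalyst, whose benzyl group covers the Si face of the iminium ion so that the furan adds to the Re face of the β-carbon; C8a follows from the (E) geometry of the dienophile (formyl trans to lactone); C7 and C4a follow from the endo arrangement (iminium under the C4a–C5 edge, lactone exo) and from the cis requirement of the oxygen bridge. The step needs regio-, endo- and face selectivity and ring closure in preference to desilylative open-chain addition: the silyloxy group fixes the regiochemistry, the bulk of the lactone next to the C6 silyloxy group favours the exo position for it, the catalyst overrides the remote C6′ centre, and an aprotic medium without silyl scavenger at −40 °C keeps silicon on oxygen until the second bond has formed.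

Step 8
Reactants: 12 endo [4+2] adduct
Product: 13 3-exo-chloro-1,4-dimethyl-7-oxabicyclo[2.2.1]heptan-2-one with 5-endo formyl and 6-exo lactone (PMB enol ether); the chlorine is on C5 and the ketone is C6
Conditions: NCS (1.6 equiv, covers residual 2), THF, −78 → −20 °C; aq. NaHCO3
Reagents that add atoms: N-chlorosuccinimide, O=C1CCC(=O)N1Cl
Why: electrophilic α-chlorination of the silyl enol ether places chlorine regiospecifically on C5 and turns the cycloreversion-prone enol ether into a ketone; exo attack is expected, but the C5 configuration is erased in step 9.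

Step 9
Reactants: 13 α-chloro oxabicyclic ketone
Product: 14 ring-opened chloroenone: 2-chloro-6-hydroxy-4-(hydroxymethylene)-3,6-dimethyl-5-lactonylcyclohex-2-en-1-one (C7 hydroxyl cis to the C8 lactone; PMB enol ether retained)
Conditions: DBU (1.5 equiv), CH2Cl2, −20 → 0 °C; aq. KHSO4
Reagents that add atoms: none
Why: E1cB β-elimination, in which deprotonation at C5 expels the bridging oxygen from C4a, gives the C4a=C5 chloroenone and leaves the oxygen on C7 on the face it held in the bridge (cis to the lactone), while the now doubly activated C8a–H enolises so that C8a becomes planar.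

Step 10
Reactants: 14 ring-opened chloroenone
Product: 15 bis(triethylsilyl) derivative of 14 (C1 enol oxygen and C7 oxygen silylated)
Conditions: Et3SiOTf (2.4 equiv), 2,6-lutidine, CH2Cl2, −78 → −20 °C; used crude
Reagents that add atoms: triethylsilyl trifluoromethanesulfonate, CC[Si](CC)(CC)OS(=O)(=O)C(F)(F)F
Why: silyl triflate with a hindered pyridine base silylates the unhindered enol oxygen at C1 and the tertiary C7 hydroxyl (O-silylation), which removes both acidic protons before the enolate chemistry and prevents a C7 alkoxide from attacking the lactone carbonyl.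

Step 11
Reactants: 16 (S)-2-methylbutan-1-ol
Product: 18 ethyl (2E,4S)-2,4-dimethylhex-2-enoate, via aldehyde 17 (not isolated)
Conditions: PhI(OAc)2, TEMPO (10 mol%), CH2Cl2, 0 → 23 °C; then Ph3P=C(CH3)CO2Et, 23 °C
Reagents that add atoms: ethyl 2-(triphenyl-λ5-phosphanylidene)propanoate, CCOC(=O)C(C)=P(c1ccccc1)(c1ccccc1)c1ccccc1
Why: nitroxyl-catalysed oxidation gives the α-chiral aldehyde without base, and the in situ Wittig reaction with the stabilised ylide gives the (E)-trisubstituted enoate before the aldehyde can epimerise.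

Step 12
Reactants: 18 ethyl (2E,4S)-2,4-dimethylhex-2-enoate
Product: 19 (2E,4S)-2,4-dimethylhex-2-en-1-ol
Conditions: iBu2AlH (2.2 equiv), CH2Cl2, −78 °C; aq. KNaC4H4O6
Reagents that add atoms: none
Why: 1,2-reduction of the enoate by the aluminium hydride at low temperature gives the allylic alcohol and leaves the alkene geometry and the allylic stereocentre untouched.

Step 13
Reactants: 19 (2E,4S)-2,4-dimethylhex-2-en-1-ol
Product: 21 ethyl (2E,4E,6S)-4,6-dimethylocta-2,4-dienoate, via enal 20 (not isolated)
Conditions: MnO2 (excess), Ph3P=CHCO2Et, CH2Cl2, 23 °C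
Reagents that add atoms: ethyl 2-(triphenyl-λ5-phosphanylidene)acetate, CCOC(=O)C=P(c1ccccc1)(c1ccccc1)c1ccccc1
Why: tandem allylic oxidation–Wittig olefination, in which MnO2 oxidises the allylic alcohol and the stabilised ylide traps the enal as the (E)-enoate, so the γ-epimerisable enal is never isolated.

Step 14
Reactants: 21 ethyl (2E,4E,6S)-4,6-dimethylocta-2,4-dienoate
Product: 22 (2E,4E,6S)-4,6-dimethylocta-2,4-dienoic acid
Conditions: LiOH, THF/MeOH/H2O, 23 °C; then 1 M HCl
Reagents that add atoms: lithium hydroxide, [Li+].[OH-]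
Why: saponification of the ethyl ester gives the dienoic acid; the ε-stereocentre is not deprotonated by hydroxide.

Step 15
Reactants: 22 (2E,4E,6S)-4,6-dimethylocta-2,4-dienoic acid
Product: 23 1-[(2E,4E,6S)-4,6-dimethylocta-2,4-dienoyl]-1H-benzotriazole
Conditions: 1-(methylsulfonyl)-1H-benzotriazole, Et3N, THF, 60 °C
Reagents that add atoms: 1-(methylsulfonyl)-1H-benzotriazole, CS(=O)(=O)n1nnc2ccccc12
Why: the carboxylate forms a mixed carboxylic–sulfonic anhydride that benzotriazolide acylates (acyl transfer), giving a neutral, storable N-acylbenzotriazole that C-acylates ketone enolates.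

Step 16
Reactants: 15 bis(triethylsilyl) chloroenone; 23 1-[(2E,4E,6S)-4,6-dimethylocta-2,4-dienoyl]-1H-benzotriazole
Product: 25 7-O-triethylsilyl 4′-O-PMB derivative of the target with ring B closed, via acyl enone 24 (not isolated)
Conditions: LiN(SiMe3)2 (1.05 equiv), THF, −78 °C; 23 (1.1 equiv); LiN(SiMe3)2 (1.05 equiv), −78 → −40 °C; AcOH; then TsOH·H2O (10 mol%), wet CH2Cl2, 0 °C
Reagents that add atoms: none
Why: vinylogous Claisen acylation, in which the amide base removes a C4 methyl proton (no α′-hydrogen exists because C7 is quaternary) and the extended enolate is acylated at its CH2 terminus because C5 is fully substituted and bears chlorine, the product being held as its stabilised enolate by the second equivalent of base; acid then cleaves the C1 silyl enol ether and cyclodehydrates the 1,5-dicarbonyl to the 4H-pyran of ring B.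

Step 17
Reactants: 25 7-O-triethylsilyl 4′-O-PMB derivative of the target
Product: 26 target (CNP0584120.1)
Conditions: CF3CO2H/CH2Cl2 (1:9), anisole (10 equiv), H2O (5 equiv), 0 → 23 °C
Reagents that add atoms: none
Why: acidolysis, in which the acid cleaves the PMB enol ether (the benzyl cation is trapped by anisole) and the tertiary silyl ether, and the freed enol tautomerises to the β-keto lactone, whose C3′ centre settles under thermodynamic control.

**Compound list**

1 | 2,5-dimethylfuran-3(2H)-one (racemic at C2) | CC1OC(C)=CC1=O | starting material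
2 | tert-butyl[(2,5-dimethylfuran-3-yl)oxy]dimethylsilane | Cc1cc(O[Si](C)(C)C(C)(C)C)c(C)o1 | intermediate
3 | ethyl (S)-3-hydroxybutanoate | CCOC(=O)C[C@H](C)O | starting material
4 | tert-butyl acetate | CC(=O)OC(C)(C)C | starting material
5 | tert-butyl (S)-5-hydroxy-3-oxohexanoate | C[C@H](O)CC(=O)CC(=O)OC(C)(C)C | intermediate
6 | (S)-6-methyloxane-2,4-dione | C[C@H]1CC(=O)CC(=O)O1 | intermediate
7 | (S)-4-[(4-methoxybenzyl)oxy]-6-methyl-5,6-dihydro-2H-pyran-2-one | C[C@H]1CC(OCc2ccc(OC)cc2)=CC(=O)O1 | intermediate
8 | (S)-3-bromo-4-[(4-methoxybenzyl)oxy]-6-methyl-5,6-dihydro-2H-pyran-2-one | C[C@H]1CC(OCc2ccc(OC)cc2)=C(Br)C(=O)O1 | intermediate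
9 | 2-[(E)-3,3-diethoxyprop-1-en-1-yl]-4,4,5,5-tetramethyl-1,3,2-dioxaborolane | CCOC(OCC)/C=C/B1OC(C)(C)C(C)(C)O1 | starting material
10 | diethyl acetal of 11 (not isolated) | CCOC(OCC)/C=C/C1=C(OCc2ccc(OC)cc2)C[C@H](C)OC1=O | intermediate
11 | (E)-3-[(6S)-4-(4-methoxybenzyloxy)-6-methyl-2-oxo-5,6-dihydro-2H-pyran-3-yl]prop-2-enal | O=C/C=C/C1=C(OCc2ccc(OC)cc2)C[C@H](C)OC1=O | intermediate
12 | endo [4+2] adduct: 2-TBS-oxy-1,4-dimethyl-7-oxabicyclo[2.2.1]hept-2-ene, 5-endo formyl, 6-exo lactone (PMB enol ether), bridge oxygen syn to lactone | C[C@@]12O[C@@](C)(C=C1O[Si](C)(C)C(C)(C)C)[C@@H](C=O)[C@@H]2C3=C(OCc4ccc(OC)cc4)C[C@H](C)OC3=O | intermediate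
13 | 3-exo-chloro-1,4-dimethyl-7-oxabicyclo[2.2.1]heptan-2-one, 5-endo formyl, 6-exo lactone (PMB enol ether); either C5 epimer serves | C[C@@]12O[C@@](C)([C@@H](Cl)C1=O)[C@@H](C=O)[C@@H]2C3=C(OCc4ccc(OC)cc4)C[C@H](C)OC3=O | intermediate
14 | 2-chloro-6-hydroxy-4-(hydroxymethylene)-3,6-dimethyl-5-lactonylcyclohex-2-en-1-one, C7 hydroxyl cis to C8 lactone, drawn as the (E)-enol | C[C@@]1(O)C(=O)C(Cl)=C(C)/C(=C/O)[C@@H]1C2=C(OCc3ccc(OC)cc3)C[C@H](C)OC2=O | intermediate
15 | bis(triethylsilyl) derivative of 14 (C1 enol ether and C7 ether) | C[C@@]1(O[Si](CC)(CC)CC)C(=O)C(Cl)=C(C)/C(=C/O[Si](CC)(CC)CC)[C@@H]1C2=C(OCc3ccc(OC)cc3)C[C@H](C)OC2=O | intermediate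
16 | (S)-2-methylbutan-1-ol | CC[C@H](C)CO | starting material
17 | (S)-2-methylbutanal (not isolated) | CC[C@H](C)C=O | intermediate
18 | ethyl (2E,4S)-2,4-dimethylhex-2-enoate | CC[C@H](C)/C=C(C)/C(=O)OCC | intermediate
19 | (2E,4S)-2,4-dimethylhex-2-en-1-ol | CC[C@H](C)/C=C(C)/CO | intermediate
20 | (2E,4S)-2,4-dimethylhex-2-enal (not isolated) | CC[C@H](C)/C=C(C)/C=O | intermediate
21 | ethyl (2E,4E,6S)-4,6-dimethylocta-2,4-dienoate | CC[C@H](C)/C=C(C)/C=C/C(=O)OCC | intermediate
22 | (2E,4E,6S)-4,6-dimethylocta-2,4-dienoic acid | CC[C@H](C)/C=C(C)/C=C/C(=O)O | intermediate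
23 | 1-[(2E,4E,6S)-4,6-dimethylocta-2,4-dienoyl]-1H-benzotriazole | CC[C@H](C)/C=C(C)/C=C/C(=O)n1nnc2ccccc12 | intermediate
24 | C4-acylated derivative of 15 (C3 ketone carrying the dienyl chain; not isolated) | C[C@@]1(O[Si](CC)(CC)CC)C(=O)C(Cl)=C(CC(=O)/C=C/C(C)=C/[C@@H](C)CC)/C(=C/O[Si](CC)(CC)CC)[C@@H]1C2=C(OCc3ccc(OC)cc3)C[C@H](C)OC2=O | intermediate
25 | 7-O-triethylsilyl 4′-O-PMB derivative of the target (ring B closed) | CC[C@H](C)/C=C(C)/C=C/C1=CC2=C(Cl)C(=O)[C@@](C)(O[Si](CC)(CC)CC)[C@@H](C3=C(OCc4ccc(OC)cc4)C[C@H](C)OC3=O)C2=CO1 | intermediate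
26 | CNP0584120.1 | CC[C@H](C)/C=C(C)/C=C/C1=CC2=C(Cl)C(=O)[C@@](C)(O)[C@@H]([C@@H]3C(=O)C[C@H](C)OC3=O)C2=CO1 | target

**Step count**

Total steps: 17. Longest linear sequence: 11 steps (3 → 26 through steps 2–10, 16 and 17).

**Steps most likely to fail**

Step 7 (proposed new method). What may go wrong:
- the silyl group may be lost after the first C–C bond has formed, so that an open-chain Michael adduct results and the second bond does not form;
- endo or facial control may be poor;
- the amine catalyst may be consumed by addition–elimination at C4′;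
- the adduct may undergo cycloreversion on warming.

Fallback (sets out from 2 and 11, returns to the route at 14): the two bonds are made one after the other by known reactions. Iminium-catalysed Mukaiyama–Michael addition of 2 to 11 is run with the same imidazolidinone as its 2,4-dinitrobenzoate salt in CH2Cl2 containing water (2 equiv) at −40 °C. After loss of the silyl group this should give the furanone aldehyde F1, with the C7–C8 bond in place and C8 set by the catalyst. C7 is set in an open transition state, so its epimer may have to be removed at this stage. NCS in MeCN at 0 °C should chlorinate the vinylogous ester at its α-carbon (future C5) to give the chlorofuranone aldehyde F2. DBU in CH2Cl2 should then add the aldehyde enolate carbon to the furanone β-carbon (intramolecular Michael addition, forming C4a–C8a) and expel the ring oxygen by β-elimination, which leads to 14.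

Step 16. What may go wrong:
- acylation at oxygen or at C5 instead of C4;
- conjugate addition of the enolate to the dienoyl donor;
- γ-deprotonation of the dihydropyranone with ring opening;
- base-induced loss of configuration at the ε-centre of the side chain.

Step 17. What may go wrong:
- acid-promoted decomposition of the chloro dienone–pyran chromophore or of the diene;
- alkylation of the product by the 4-methoxybenzyl cation;
- migration of the lactone acyl group to the C7 hydroxyl.

Fallback (sets out from 14, returns at 26): the PMB group is exchanged for silicon before the acid-sensitive dienyl pyran exists. CF3CO2H and anisole convert 14 into the free 4′-enol F3. Et3SiOTf (3.6 equiv) and 2,6-lutidine give the tris(triethylsilyl) compound F4. Acylation with 23 as in step 16 gives the C4-acylated tris(silyl) intermediate F5. TsOH·H2O in wet CH2Cl2 cleaves both silyl enol ethers and closes ring B to the 7-O-triethylsilyl target F6. HF·pyridine in THF/pyridine at 0 °C then frees the C7 hydroxyl to give 26.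

**Further compounds**

F1 | step 7 | 3-(2,5-dimethyl-3-oxo-2,3-dihydrofuran-2-yl)-3-[(6S)-4-(4-methoxybenzyloxy)-6-methyl-2-oxo-5,6-dihydro-2H-pyran-3-yl]propanal, C7 and C8 configured as in 14 | CC1=CC(=O)[C@@](C)(O1)[C@H](CC=O)C2=C(OCc3ccc(OC)cc3)C[C@H](C)OC2=O
F2 | step 7 | 4-chloro derivative of F1 (chlorine on the future C5) | CC1=C(Cl)C(=O)[C@@](C)(O1)[C@H](CC=O)C2=C(OCc3ccc(OC)cc3)C[C@H](C)OC2=O
F3 | step 17 | 14 without the PMB group (4′-enol free) | C[C@@]1(O)C(=O)C(Cl)=C(C)/C(=C/O)[C@@H]1C2=C(O)C[C@H](C)OC2=O
F4 | step 17 | tris(triethylsilyl) derivative of F3 (C1 enol, C7 and C4′ oxygens) | C[C@@]1(O[Si](CC)(CC)CC)C(=O)C(Cl)=C(C)/C(=C/O[Si](CC)(CC)CC)[C@@H]1C2=C(O[Si](CC)(CC)CC)C[C@H](C)OC2=O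
F5 | step 17 | C4-acylated derivative of F4 | C[C@@]1(O[Si](CC)(CC)CC)C(=O)C(Cl)=C(CC(=O)/C=C/C(C)=C/[C@@H](C)CC)/C(=C/O[Si](CC)(CC)CC)[C@@H]1C2=C(O[Si](CC)(CC)CC)C[C@H](C)OC2=O
F6 | step 17 | 7-O-triethylsilyl ether of the target | CC[C@H](C)/C=C(C)/C=C/C1=CC2=C(Cl)C(=O)[C@@](C)(O[Si](CC)(CC)CC)[C@@H]([C@@H]3C(=O)C[C@H](C)OC3=O)C2=CO1
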